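**Assumption:** the target has no stereocentre (it is achiral), so no enantiocontrol is needed; compounds 1, 6, 7 and 10 are taken as commercial.

## Retrosynthetic overview

1. The target is two gigantol units joined by one CH2; the last step is hydrogenolysis of three benzyl ethers.
2. The bridging CH2 comes from a diarylmethanol by ionic deoxygenation (the MOM group is lost in the same pot). The carbinol is cut into a ring B aryllithium, metalated between OMOM and OMe, and a ring C benzaldehyde.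
3. Both ArCH2CH2Ar arms come from B-alkyl Suzuki–Miyaura couplings of aryl bromides with one alkylborane, made once from 4-(benzyloxy)-3-methoxystyrene and 9-BBN and used in two portions.
4. The ring C aldehyde comes from 5-bromoresorcinol by Vilsmeier formylation, para-selective O-benzylation and O-methylation; the ring B bromide is the MOM ether of 3-bromo-5-methoxyphenol.
5. No ring is built: all four benzene rings are bought and only the C–C bonds between them are made.

## Route

Step 1
Reactants: 1 5-bromoresorcinol (5-bromobenzene-1,3-diol)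
Product: 3 2-bromo-4,6-dihydroxybenzaldehyde, via aryl iminium chloride 2 (not isolated)
Conditions: POCl3, DMF, MeCN, 0 °C to rt; then H2O, 50 °C
Reagents that add atoms: N,N-dimethylformamide CN(C)C=O; water O
Why: Vilsmeier–Haack formylation goes, as with resorcinol and orcinol, at the carbon para to one OH and ortho to the other (next to Br) and not between the two OH groups, and water hydrolyses the iminium salt to the aldehyde.

Step 2
Reactants: 3 2-bromo-4,6-dihydroxybenzaldehyde
Product: 4 4-(benzyloxy)-2-bromo-6-hydroxybenzaldehyde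
Conditions: BnBr (1.05 equiv), KHCO3, MeCN, 60 °C
Reagents that add atoms: benzyl bromide BrCc1ccccc1
Why: In this Williamson etherification the 6-OH is tied up in a hydrogen bond to the aldehyde, so the weak base alkylates only the free, more acidic para 4-OH.

Step 3
Reactants: 4 4-(benzyloxy)-2-bromo-6-hydroxybenzaldehyde
Product: 5 4-(benzyloxy)-2-bromo-6-methoxybenzaldehyde
Conditions: MeI, K2CO3, DMF, 40 °C
Reagents that add atoms: iodomethane CI
Why: Williamson methylation of the remaining chelated phenol with the stronger base fixes the ortho-OMe and para-OBn pattern of ring C.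

Step 4
Reactants: 6 4-(benzyloxy)-3-methoxystyrene (1.05 equiv); 7 9-borabicyclo[3.3.1]nonane (9-BBN, 1.0 equiv)
Product: 8 9-{2-[4-(benzyloxy)-3-methoxyphenyl]ethyl}-9-borabicyclo[3.3.1]nonane
Conditions: 9-BBN (0.5 M in THF), THF, 0 °C to rt, 4 h; run on a scale that covers steps 5 and 7, kept as a THF stock solution under Ar
Reagents that add atoms: none
Why: Anti-Markovnikov hydroboration of the styrene by 9-BBN places boron on the terminal carbon, and the slight excess of styrene leaves no B–H that could later reduce an aldehyde.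

Step 5
Reactants: 5 4-(benzyloxy)-2-bromo-6-methoxybenzaldehyde; 8 9-{2-[4-(benzyloxy)-3-methoxyphenyl]ethyl}-9-borabicyclo[3.3.1]nonane (1.3 equiv, THF solution from step 4)
Product: 9 4-(benzyloxy)-2-{2-[4-(benzyloxy)-3-methoxyphenyl]ethyl}-6-methoxybenzaldehyde
Conditions: Pd(dppf)Cl2 (5 mol %), aq K3PO4 (3 equiv), THF/DMF, 50 °C
Reagents that add atoms: none
Why: B-alkyl Suzuki–Miyaura coupling gives the saturated two-carbon arm directly; the ortho-formyl group activates the bromide towards oxidative addition, and the borane, held as its hydroxyborate, does not touch the aldehyde.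

Step 6
Reactants: 10 3-bromo-5-methoxyphenol
Product: 11 1-bromo-3-methoxy-5-(methoxymethoxy)benzene
Conditions: NaH, MOMCl, THF/DMF, 0 °C to rt
Reagents that add atoms: chloromethyl methyl ether COCCl
Why: O-alkylation of the sodium phenoxide installs the MOM acetal, which protects the phenol and later directs the metalation.

Step 7
Reactants: 11 1-bromo-3-methoxy-5-(methoxymethoxy)benzene; 8 9-{2-[4-(benzyloxy)-3-methoxyphenyl]ethyl}-9-borabicyclo[3.3.1]nonane (1.3 equiv, THF solution from step 4)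
Product: 12 1-(benzyloxy)-2-methoxy-4-{2-[3-methoxy-5-(methoxymethoxy)phenyl]ethyl}benzene
Conditions: Pd(dppf)Cl2 (5 mol %), aq K3PO4 (3 equiv), THF/DMF, 65 °C
Reagents that add atoms: none
Why: The same B-alkyl Suzuki–Miyaura coupling gives the doubly protected gigantol; MOM and benzyl ethers are stable to the aqueous base.

Step 8
Reactants: 12 1-(benzyloxy)-2-methoxy-4-{2-[3-methoxy-5-(methoxymethoxy)phenyl]ethyl}benzene (1.3 equiv); 9 4-(benzyloxy)-2-{2-[4-(benzyloxy)-3-methoxyphenyl]ethyl}-6-methoxybenzaldehyde (1.0 equiv)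
Product: 14 {4-(benzyloxy)-2-{2-[4-(benzyloxy)-3-methoxyphenyl]ethyl}-6-methoxyphenyl}{4-{2-[4-(benzyloxy)-3-methoxyphenyl]ethyl}-2-methoxy-6-(methoxymethoxy)phenyl}methanol (racemic), via aryllithium 13 (not isolated)
Conditions: n-BuLi (1.25 equiv), TMEDA, THF, −10 to 0 °C, 1.5 h; then 9, −78 °C to rt; H2O
Reagents that add atoms: none
Why: Directed ortho-metalation takes the only hydrogen flanked by two coordinating oxygens (OMOM and OMe), and the aryllithium adds 1,2 to the non-enolisable aldehyde; the carbinol centre forms racemic and is removed in step 9.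

Step 9
Reactants: 14 {4-(benzyloxy)-2-{2-[4-(benzyloxy)-3-methoxyphenyl]ethyl}-6-methoxyphenyl}{4-{2-[4-(benzyloxy)-3-methoxyphenyl]ethyl}-2-methoxy-6-(methoxymethoxy)phenyl}methanol
Product: 15 2-({4-(benzyloxy)-2-{2-[4-(benzyloxy)-3-methoxyphenyl]ethyl}-6-methoxyphenyl}methyl)-5-{2-[4-(benzyloxy)-3-methoxyphenyl]ethyl}-3-methoxyphenol
Conditions: Et3SiH (6 equiv), then TFA (15 vol %), CH2Cl2, 0 °C to rt
Reagents that add atoms: none
Why: In this ionic hydrogenation the acid ionises the electron-rich doubly benzylic alcohol and the silane delivers hydride to the diarylmethyl cation; TFA also cleaves the phenolic MOM acetal and the silane reduces the methoxymethyl cation, so it cannot alkylate the arenes.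

Step 10
Reactants: 15 2-({4-(benzyloxy)-2-{2-[4-(benzyloxy)-3-methoxyphenyl]ethyl}-6-methoxyphenyl}methyl)-5-{2-[4-(benzyloxy)-3-methoxyphenyl]ethyl}-3-methoxyphenol
Product: 16 2-({4-hydroxy-2-[2-(4-hydroxy-3-methoxyphenyl)ethyl]-6-methoxyphenyl}methyl)-5-[2-(4-hydroxy-3-methoxyphenyl)ethyl]-3-methoxyphenol (target CNP0079000.0)
Conditions: H2 (1 atm), Pd/C (10 %), EtOAc/MeOH, rt
Reagents that add atoms: none
Why: Catalytic hydrogenolysis removes the three benzyl ethers, while the methyl ethers and the diarylmethane CH2 are inert.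

## Compound list

1 | 5-bromoresorcinol (5-bromobenzene-1,3-diol) | Oc1cc(O)cc(Br)c1 | starting material
2 | N-[(2-bromo-4,6-dihydroxyphenyl)methylidene]-N-methylmethanaminium chloride (not isolated) | C[N+](C)=Cc1c(O)cc(O)cc1Br.[Cl-] | intermediate
3 | 2-bromo-4,6-dihydroxybenzaldehyde | O=Cc1c(O)cc(O)cc1Br | intermediate
4 | 4-(benzyloxy)-2-bromo-6-hydroxybenzaldehyde | O=Cc1c(O)cc(OCc2ccccc2)cc1Br | intermediate
5 | 4-(benzyloxy)-2-bromo-6-methoxybenzaldehyde | COc1cc(OCc2ccccc2)cc(Br)c1C=O | intermediate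
6 | 4-(benzyloxy)-3-methoxystyrene (1-(benzyloxy)-4-ethenyl-2-methoxybenzene) | C=Cc1ccc(OCc2ccccc2)c(OC)c1 | starting material
7 | 9-borabicyclo[3.3.1]nonane (9-BBN) | B1C2CCCC1CCC2 | starting material
8 | 9-{2-[4-(benzyloxy)-3-methoxyphenyl]ethyl}-9-borabicyclo[3.3.1]nonane (THF stock solution) | COc1cc(CCB2C3CCCC2CCC3)ccc1OCc1ccccc1 | intermediate
9 | 4-(benzyloxy)-2-{2-[4-(benzyloxy)-3-methoxyphenyl]ethyl}-6-methoxybenzaldehyde | COc1cc(OCc2ccccc2)cc(CCc2ccc(OCc3ccccc3)c(OC)c2)c1C=O | intermediate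
10 | 3-bromo-5-methoxyphenol | COc1cc(O)cc(Br)c1 | starting material
11 | 1-bromo-3-methoxy-5-(methoxymethoxy)benzene | COCOc1cc(OC)cc(Br)c1 | intermediate
12 | 1-(benzyloxy)-2-methoxy-4-{2-[3-methoxy-5-(methoxymethoxy)phenyl]ethyl}benzene | COCOc1cc(OC)cc(CCc2ccc(OCc3ccccc3)c(OC)c2)c1 | intermediate
13 | {4-{2-[4-(benzyloxy)-3-methoxyphenyl]ethyl}-2-methoxy-6-(methoxymethoxy)phenyl}lithium (not isolated) | COCOc1cc(CCc2ccc(OCc3ccccc3)c(OC)c2)cc(OC)c1[Li] | intermediate
14 | {4-(benzyloxy)-2-{2-[4-(benzyloxy)-3-methoxyphenyl]ethyl}-6-methoxyphenyl}{4-{2-[4-(benzyloxy)-3-methoxyphenyl]ethyl}-2-methoxy-6-(methoxymethoxy)phenyl}methanol, racemic | COCOc1cc(CCc2ccc(OCc3ccccc3)c(OC)c2)cc(OC)c1C(O)c1c(CCc2ccc(OCc3ccccc3)c(OC)c2)cc(OCc2ccccc2)cc1OC | intermediate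
15 | 2-({4-(benzyloxy)-2-{2-[4-(benzyloxy)-3-methoxyphenyl]ethyl}-6-methoxyphenyl}methyl)-5-{2-[4-(benzyloxy)-3-methoxyphenyl]ethyl}-3-methoxyphenol | Oc1cc(CCc2ccc(OCc3ccccc3)c(OC)c2)cc(OC)c1Cc1c(CCc2ccc(OCc3ccccc3)c(OC)c2)cc(OCc2ccccc2)cc1OC | intermediate
16 | 2-({4-hydroxy-2-[2-(4-hydroxy-3-methoxyphenyl)ethyl]-6-methoxyphenyl}methyl)-5-[2-(4-hydroxy-3-methoxyphenyl)ethyl]-3-methoxyphenol (achiral) | COc1cc(CCc2cc(O)c(Cc3c(CCc4ccc(O)c(OC)c4)cc(O)cc3OC)c(OC)c2)ccc1O | target

## Step count and risks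

Total step count: 10. Longest linear sequence: 7 (steps 1, 2, 3, 5, 8, 9, 10); step 4 supplies the alkylborane for both couplings, and steps 6 and 7 form the ring B branch.

The three steps most likely to fail:

**Step 5** (the alkylborane may reduce the ortho-bromo aldehyde, and the bromide is hindered). The fallback sets out from 5. Compound 5 is coupled with styrene 6 in a Mizoroki–Heck reaction (Pd(OAc)2, n-Bu4NCl, NaHCO3, DMF, 90 °C) to give (E)-4-(benzyloxy)-2-{2-[4-(benzyloxy)-3-methoxyphenyl]ethenyl}-6-methoxybenzaldehyde F1. The alkene alone is then hydrogenated over Pd/C poisoned with Ph2S (H2 1 atm, EtOAc, rt), which leaves the aryl aldehyde and the benzyl ethers untouched, and the route is rejoined at 9.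

**Step 8** (a carbinol with four ortho substituents must form, and the benzyl ethers must survive n-BuLi). The fallback sets out from 12 and uses 9, and replaces carbonyl addition by an sp2–sp3 cross-coupling. Aldehyde 9 is reduced (NaBH4, MeOH/THF, 0 °C) to {4-(benzyloxy)-2-{2-[4-(benzyloxy)-3-methoxyphenyl]ethyl}-6-methoxyphenyl}methanol F2. F2 is converted with SOCl2 (CH2Cl2, 0 °C, used crude at once) into 5-(benzyloxy)-1-{2-[4-(benzyloxy)-3-methoxyphenyl]ethyl}-2-(chloromethyl)-3-methoxybenzene F3. Compound 12 is lithiated as before to 13 and transmetalated with ZnCl2 to {4-{2-[4-(benzyloxy)-3-methoxyphenyl]ethyl}-2-methoxy-6-(methoxymethoxy)phenyl}zinc chloride F4. Negishi coupling of F4 with F3 (Pd(OAc)2, SPhos, THF, 50 °C) gives 5-(benzyloxy)-1-{2-[4-(benzyloxy)-3-methoxyphenyl]ethyl}-2-({4-{2-[4-(benzyloxy)-3-methoxyphenyl]ethyl}-2-methoxy-6-(methoxymethoxy)phenyl}methyl)-3-methoxybenzene F5, which is the methoxymethyl ether of 15. HCl in MeOH/THF at 40 °C removes the MOM group and the route is rejoined at 15, so step 9 is not needed.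

**Step 9** (the diarylmethyl cation could cyclise onto the neighbouring arylethyl arm, or benzyl ethers could be lost or migrate in TFA). The fallback sets out from 14. Carbinol 14 is hydrogenolysed (H2 3 atm, Pd(OH)2/C, EtOAc/AcOH, rt), which removes the benzylic hydroxyl and the three benzyl ethers in one operation and gives 4-({4-[2-(4-hydroxy-3-methoxyphenyl)ethyl]-2-methoxy-6-(methoxymethoxy)phenyl}methyl)-3-[2-(4-hydroxy-3-methoxyphenyl)ethyl]-5-methoxyphenol F6, which is the methoxymethyl ether of the target. Brief treatment with HCl in MeOH at 40 °C cleaves the acetal and gives 16 directly.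

## Further compounds

F1 | step 5 | (E)-4-(benzyloxy)-2-{2-[4-(benzyloxy)-3-methoxyphenyl]ethenyl}-6-methoxybenzaldehyde | COc1cc(OCc2ccccc2)cc(/C=C/c2ccc(OCc3ccccc3)c(OC)c2)c1C=O
F2 | step 8 | {4-(benzyloxy)-2-{2-[4-(benzyloxy)-3-methoxyphenyl]ethyl}-6-methoxyphenyl}methanol | COc1cc(OCc2ccccc2)cc(CCc2ccc(OCc3ccccc3)c(OC)c2)c1CO
F3 | step 8 | 5-(benzyloxy)-1-{2-[4-(benzyloxy)-3-methoxyphenyl]ethyl}-2-(chloromethyl)-3-methoxybenzene | COc1cc(OCc2ccccc2)cc(CCc2ccc(OCc3ccccc3)c(OC)c2)c1CCl
F4 | step 8 | {4-{2-[4-(benzyloxy)-3-methoxyphenyl]ethyl}-2-methoxy-6-(methoxymethoxy)phenyl}zinc chloride | COCOc1cc(CCc2ccc(OCc3ccccc3)c(OC)c2)cc(OC)c1[Zn]Cl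
F5 | step 8 | 5-(benzyloxy)-1-{2-[4-(benzyloxy)-3-methoxyphenyl]ethyl}-2-({4-{2-[4-(benzyloxy)-3-methoxyphenyl]ethyl}-2-methoxy-6-(methoxymethoxy)phenyl}methyl)-3-methoxybenzene | COCOc1cc(CCc2ccc(OCc3ccccc3)c(OC)c2)cc(OC)c1Cc1c(CCc2ccc(OCc3ccccc3)c(OC)c2)cc(OCc2ccccc2)cc1OC
F6 | step 9 | 4-({4-[2-(4-hydroxy-3-methoxyphenyl)ethyl]-2-methoxy-6-(methoxymethoxy)phenyl}methyl)-3-[2-(4-hydroxy-3-methoxyphenyl)ethyl]-5-methoxyphenol | COCOc1cc(CCc2ccc(O)c(OC)c2)cc(OC)c1Cc1c(CCc2ccc(O)c(OC)c2)cc(O)cc1OC
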